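A direct plan would set C5 and C6 on an open chain by an amine-catalysed Michael addition that gives the nitro aldehyde A1,
would elaborate A1 into the acyl chloride A2, which carries a 2-methoxyallyl silyl ether,
would close the ring by C-acylation of that enol ether to the vinylogous ester A3,
and would then move the carbonyl group from C4 to C1.
Its weakest steps would be the ring closure (acylation of an enol ether by an unactivated acyl chloride would have no close precedent and would compete with enol ether protonation and polyene cyclisation),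
the hydride reduction of A3 (the C4 hydroxyl would have to come out cis to the chain on facial bias alone),
and the carbonyl transposition (about six steps of silyl ether exchange and redox change that would add no complexity).

The cyclohexenone is cut at C4–C5 and C1–C6, because its C2=C3 enol ether is a Diels–Alder retron: a 1,2,4-trioxygenated butadiene supplies C1–C4 with the methoxy group in place, (E)-crotonaldehyde supplies C6, C5 and the first carbon of the side chain. One catalytic endo cycloaddition should close the only ring and set C4, C5 and C6 together (C4–O cis to C5 by the endo rule, C6–Me trans to C5 from the E alkene). The farnesyl group is completed by an sp3–sp2 Negishi coupling that keeps the 2E alkene. No enol ether acylation, no reagent-controlled ketone reduction and no carbonyl transposition remain.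

Key step: step 5

Numbering: ring C1 (C=O), C2 (OMe), C3, C4 (OH), C5 (side chain), C6 (Me); the diene carbons C1–C4 become ring C1–C4; farnesyl = (2E,6E)-3,7,11-trimethyldodeca-2,6,10-trien-1-yl.
Assumption 1: the mode of induction of the oxazaborolidinium catalyst in step 5 is taken by analogy from its formyl C–H···O binding model; the catalyst enantiomer is chosen to deliver (1S,4S,5R,6R)-7.
Assumption 2: geranylacetone is used as the pure (5E) isomer.

**Step 1**
Reactants: 1 but-2-yne-1,4-diol
Product: 2 4-hydroxybut-2-yn-1-yl pivalate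
Conditions: 1 (3 equiv), t-BuCOCl (1 equiv), pyridine (1.2 equiv), THF, 0 °C to rt
Reagents that add atoms: pivaloyl chloride, CC(C)(C)C(Cl)=O
Why: O-Acylation of a symmetrical diol used in excess should give the mono-ester statistically, and the pivaloyl group is chosen because it resists the later methanol addition yet is removed by hydride.

**Step 2**
Reactants: 2 4-hydroxybut-2-yn-1-yl pivalate
Product: 3 4-oxobut-2-yn-1-yl pivalate
Conditions: MnO2 (activated, 15 equiv), CH2Cl2, rt
Reagents that add atoms: none
Why: MnO2 oxidation is selective for propargylic alcohols and stops at the aldehyde, the ester being inert.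

**Step 3**
Reactants: 3 4-oxobut-2-yn-1-yl pivalate
Product: 4 (E)-2-methoxy-4-oxobut-2-en-1-yl pivalate
Conditions: MeOH (3 equiv), 1,4-diazabicyclo[2.2.2]octane (10 mol %), CH2Cl2, 0 °C
Reagents that add atoms: methanol, CO
Why: Amine-catalysed oxa-Michael addition of methanol to the ynal places the methoxy group on the β-carbon (the future C2), and the alkene geometry is of no consequence because this bond becomes the central single bond of the diene.

**Step 4**
Reactants: 4 (E)-2-methoxy-4-oxobut-2-en-1-yl pivalate
Product: 5 (1Z,3E)-2-methoxy-4-(triisopropylsilyloxy)buta-1,3-dien-1-yl pivalate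
Conditions: i-Pr3SiOSO2CF3 (1.1 equiv), Et3N (2 equiv), Et2O, −20 °C to rt
Reagents that add atoms: triisopropylsilyl trifluoromethanesulfonate, CC(C)[Si](OS(=O)(=O)C(F)(F)F)(C(C)C)C(C)C
Why: Soft enolisation (silyl triflate and tertiary amine): O-silylation of the vinylogous formate gives an oxocarbenium ion whose only acidic position is the CH2OPiv group, so deprotonation should give the 1-silyloxydiene with the usual E geometry at C3=C4 and, as expected for a 1,2-dioxygenated alkene, the pivaloyloxy group cis to methoxy (1Z), the isomer that can reach the s-cis form.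

**Step 5**
Reactants: 5 (1Z,3E)-2-methoxy-4-(triisopropylsilyloxy)buta-1,3-dien-1-yl pivalate; 6 (E)-but-2-enal (crotonaldehyde)
Product: 8 (1S,4R,5S,6R)-5-(hydroxymethyl)-2-methoxy-6-methyl-4-(triisopropylsilyloxy)cyclohex-2-en-1-ol, via cycloadduct aldehyde 7 (not isolated)
Conditions: 1-(2-methylphenyl)-3,3-diphenyltetrahydro-1H,3H-pyrrolo[1,2-c][1,3,2]oxazaborole (20 mol %, the enantiomer that furnishes the drawn configuration of 7), HN(SO2CF3)2 (17 mol %), 6 (1.5 equiv), CH2Cl2, −78 °C; then i-Bu2AlH (6 equiv), −78 to −20 °C; aq potassium sodium tartrate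
Reagents that add atoms: none
Why: Asynchronous concerted [4+2] cycloaddition (Diels–Alder reaction) between diene 5 and the enal bound s-trans to the cationic boron Lewis acid; the closest known reaction type is the oxazaborolidinium-catalysed Diels–Alder reaction of silyloxydienes with α,β-unsaturated aldehydes. The only ring closes suprafacially on both partners by forming C1–C6 and C4–C5, and the new double bond appears at C2=C3, where the target has its enol ether. C6 and C5 should come out trans because the E geometry of 6 is carried over, C4–O and the C5 formyl group cis because the activated formyl group lies endo under the diene, C1 follows from the 1Z geometry but is erased in step 6, and the absolute sense is set by the catalyst, which should leave the C2-Si, C3-Re face of 6 open. Regioselectivity is needed and is secured by the 4-silyloxy and 2-methoxy groups, which both raise the HOMO coefficient at C1 of the diene, so that C1 bonds to the β-carbon of the enal and C4 to the α-carbon. Addition to C=C must win over addition to the formyl group (hetero-Diels–Alder, vinylogous Mukaiyama aldol), which the weakly donating pivaloyloxy group at the nucleophilic terminus and the temperature of −78 °C should favour. The β-silyloxy aldehyde 7 is not isolated because it could eliminate or epimerise at C5: i-Bu2AlH reduces it and cleaves the pivalate in the same flask.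

**Step 6**
Reactants: 8 (1S,4R,5S,6R)-5-(hydroxymethyl)-2-methoxy-6-methyl-4-(triisopropylsilyloxy)cyclohex-2-en-1-ol
Product: 9 (4R,5S,6R)-5-(hydroxymethyl)-2-methoxy-6-methyl-4-(triisopropylsilyloxy)cyclohex-2-en-1-one
Conditions: MnO2 (activated, 20 equiv), CH2Cl2, rt
Reagents that add atoms: none
Why: MnO2 oxidation takes only the allylic alcohol at C1 (any C1 epimer would converge), turns the acid-labile enol ether into a robust 2-methoxy enone, and leaves the primary alcohol and the already trans (equatorial) C6 methyl alone.

**Step 7**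
Reactants: 9 (4R,5S,6R)-5-(hydroxymethyl)-2-methoxy-6-methyl-4-(triisopropylsilyloxy)cyclohex-2-en-1-one
Product: 10 (4S,5R,6R)-5-(iodomethyl)-2-methoxy-6-methyl-4-(triisopropylsilyloxy)cyclohex-2-en-1-one
Conditions: I2 (1.3 equiv), PPh3 (1.3 equiv), imidazole (3 equiv), CH2Cl2, 0 °C
Reagents that add atoms: iodine, II
Why: Appel-type iodination converts the primary alcohol by SN2 displacement of its alkoxyphosphonium ion under imidazole buffering, which spares the silyl ether and should not enolise C6.

**Step 8**
Reactants: 11 (5E)-6,10-dimethylundeca-5,9-dien-2-one (geranylacetone)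
Product: 13 (5E)-6,10-dimethylundeca-5,9-dien-1-yne, via enol phosphate 12 (not isolated)
Conditions: LiN(i-Pr)2 (1.05 equiv), THF, −78 °C; ClP(O)(OEt)2 (1.1 equiv), −78 °C to rt; then LiN(i-Pr)2 (2.3 equiv), −78 °C to rt
Reagents that add atoms: none
Why: One-flask conversion of a methyl ketone into a terminal alkyne: the kinetic methyl-side enolate is trapped as the enol phosphate, which undergoes base-induced β-elimination, and the remote trisubstituted alkenes are not touched.

**Step 9**
Reactants: 13 (5E)-6,10-dimethylundeca-5,9-dien-1-yne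
Product: 15 (1E,5E)-1-iodo-2,6,10-trimethylundeca-1,5,9-triene, via alkenylalane 14 (not isolated)
Conditions: Me3Al (2 equiv), Cp2ZrCl2 (0.25 equiv), CH2Cl2, 0 °C to rt; then I2 (1.2 equiv), THF, −30 to 0 °C
Reagents that add atoms: trimethylaluminium, C[Al](C)C; iodine, II
Why: Zirconium-catalysed carboalumination of a terminal alkyne (Negishi) adds methyl and aluminium syn with the metal at the terminus, and iodinolysis of the C–Al bond with retention should give the (E)-alkenyl iodide.

**Step 10**
Reactants: 10 (4S,5R,6R)-5-(iodomethyl)-2-methoxy-6-methyl-4-(triisopropylsilyloxy)cyclohex-2-en-1-one; 15 (1E,5E)-1-iodo-2,6,10-trimethylundeca-1,5,9-triene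
Product: 17 (4R,5R,6R)-5-farnesyl-2-methoxy-6-methyl-4-(triisopropylsilyloxy)cyclohex-2-en-1-one, via alkylzinc iodide 16 (not isolated)
Conditions: Zn dust (3 equiv, activated with BrCH2CH2Br and Me3SiCl), LiCl, THF, 35 °C; then 15 (1.2 equiv), PdCl2(dppf) (5 mol %), THF/N,N-dimethylacetamide, rt to 45 °C
Reagents that add atoms: none
Why: Negishi coupling: zinc inserts into the primary C–I bond to an alkylzinc halide that tolerates ketone and silyl ether, and zerovalent palladium with the wide-bite-angle dppf ligand joins it to the alkenyl iodide with retention of the E geometry, reductive elimination outrunning β-hydride elimination and C5 staying untouched.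

**Step 11**
Reactants: 17 (4R,5R,6R)-5-farnesyl-2-methoxy-6-methyl-4-(triisopropylsilyloxy)cyclohex-2-en-1-one
Product: 18 (4R,5R,6R)-5-farnesyl-4-hydroxy-2-methoxy-6-methylcyclohex-2-en-1-one (CNP0534154.1)
Conditions: HF·pyridine, pyridine, THF, 0 °C to rt
Reagents that add atoms: none
Why: Fluoride-induced cleavage of the silyl ether with pyridine-buffered HF should free the C4 hydroxyl without the base that could isomerise the γ-hydroxy enone to a 1,4-dione, and no stereocentre is affected.

**Compound list**

1 | but-2-yne-1,4-diol | OCC#CCO | starting material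
2 | 4-hydroxybut-2-yn-1-yl pivalate | CC(C)(C)C(=O)OCC#CCO | intermediate
3 | 4-oxobut-2-yn-1-yl pivalate | CC(C)(C)C(=O)OCC#CC=O | intermediate
4 | (E)-2-methoxy-4-oxobut-2-en-1-yl pivalate | CC(C)(C)C(=O)OC/C(OC)=C\C=O | intermediate
5 | (1Z,3E)-2-methoxy-4-(triisopropylsilyloxy)buta-1,3-dien-1-yl pivalate | CC(C)(C)C(=O)O/C=C(OC)/C=C/O[Si](C(C)C)(C(C)C)C(C)C | intermediate
6 | (E)-but-2-enal (crotonaldehyde) | C/C=C/C=O | starting material
7 | (1S,4S,5R,6R)-5-formyl-2-methoxy-6-methyl-4-(triisopropylsilyloxy)cyclohex-2-en-1-yl pivalate | COC1=C[C@H](O[Si](C(C)C)(C(C)C)C(C)C)[C@H](C=O)[C@@H](C)[C@@H]1OC(=O)C(C)(C)C | intermediate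
8 | (1S,4R,5S,6R)-5-(hydroxymethyl)-2-methoxy-6-methyl-4-(triisopropylsilyloxy)cyclohex-2-en-1-ol | COC1=C[C@H](O[Si](C(C)C)(C(C)C)C(C)C)[C@H](CO)[C@@H](C)[C@@H]1O | intermediate
9 | (4R,5S,6R)-5-(hydroxymethyl)-2-methoxy-6-methyl-4-(triisopropylsilyloxy)cyclohex-2-en-1-one | COC1=C[C@H](O[Si](C(C)C)(C(C)C)C(C)C)[C@H](CO)[C@@H](C)C1=O | intermediate
10 | (4S,5R,6R)-5-(iodomethyl)-2-methoxy-6-methyl-4-(triisopropylsilyloxy)cyclohex-2-en-1-one | COC1=C[C@H](O[Si](C(C)C)(C(C)C)C(C)C)[C@H](CI)[C@@H](C)C1=O | intermediate
11 | (5E)-6,10-dimethylundeca-5,9-dien-2-one (geranylacetone) | CC(=O)CC/C=C(\C)CCC=C(C)C | starting material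
12 | diethyl (5E)-6,10-dimethylundeca-1,5,9-trien-2-yl phosphate | C=C(OP(=O)(OCC)OCC)CC/C=C(\C)CCC=C(C)C | intermediate
13 | (5E)-6,10-dimethylundeca-5,9-dien-1-yne | C#CCC/C=C(\C)CCC=C(C)C | intermediate
14 | dimethyl[(1E,5E)-2,6,10-trimethylundeca-1,5,9-trien-1-yl]alane | C[Al](C)/C=C(\C)CC/C=C(\C)CCC=C(C)C | intermediate
15 | (1E,5E)-1-iodo-2,6,10-trimethylundeca-1,5,9-triene | I/C=C(\C)CC/C=C(\C)CCC=C(C)C | intermediate
16 | {[(1R,2R,6S)-4-methoxy-2-methyl-3-oxo-6-(triisopropylsilyloxy)cyclohex-4-en-1-yl]methyl}zinc iodide (alkylzinc iodide from 10) | COC1=C[C@H](O[Si](C(C)C)(C(C)C)C(C)C)[C@H](C[Zn]I)[C@@H](C)C1=O | intermediate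
17 | (4R,5R,6R)-5-farnesyl-2-methoxy-6-methyl-4-(triisopropylsilyloxy)cyclohex-2-en-1-one | COC1=C[C@H](O[Si](C(C)C)(C(C)C)C(C)C)[C@H](C/C=C(\C)CC/C=C(\C)CCC=C(C)C)[C@@H](C)C1=O | intermediate
18 | (4R,5R,6R)-5-farnesyl-4-hydroxy-2-methoxy-6-methylcyclohex-2-en-1-one | COC1=C[C@H](O)[C@H](C/C=C(\C)CC/C=C(\C)CCC=C(C)C)[C@@H](C)C1=O | target

**Step count and risks**

Total step count: 11. Longest linear sequence: 9 steps (steps 1 to 7, 10 and 11); steps 8 and 9 form the side-chain branch.

Steps most likely to fail:

Step 5. The nucleophilic diene terminus may add to the formyl carbon instead of the C=C bond, a stepwise Michael pathway may erode the cis relation between C4–O and C5, or the α-unsubstituted enal may be bound by the catalyst with poor facial discrimination. The fallback changes the dienophile to a two-point-binding imide that has no free carbonyl group. It sets out from 5, which would be combined with 3-[(E)-but-2-enoyl]-1,3-oxazolidin-2-one F1 under Cu(SbF6)2 with (R,R)-2,2′-(propane-2,2-diyl)bis(4-tert-butyl-4,5-dihydro-1,3-oxazole) (10 mol %, a chelating complex of divalent copper, CH2Cl2, −40 °C). The square-planar chelate model predicts attack on the same C2-Si face and should give (1S,4S,5R,6R)-2-methoxy-6-methyl-5-(2-oxo-1,3-oxazolidine-3-carbonyl)-4-(triisopropylsilyloxy)cyclohex-2-en-1-yl pivalate F2. LiAlH4 (THF, 0 °C) would then cleave the imide and the pivalate reductively, and the fallback comes back to the route at 8.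

Step 10. Zinc insertion may be slow next to the bulky silyl ether, the alkylzinc may be quenched or attack its own enone, or β-hydride elimination may compete. The fallback is a nickel-catalysed reductive cross-electrophile coupling, which needs no preformed organometallic: the primary radical formed from the iodide is captured by an alkenylnickel species. It sets out from 10 and 15 (NiI2 10 mol %, 4,4′-di-tert-butyl-2,2′-bipyridine, Mn powder, N,N-dimethylacetamide, rt) and comes back at 17; no new compound is made.

Step 4. Enolisation may give the diene with the pivaloyloxy group on the inside of C1=C2 (unreactive in the cycloaddition), or the diene may not survive its preparation. The fallback builds the diene from the other end, so that the pivaloyloxy group is introduced by O-acylation of an s-trans dienolate. It replaces steps 1 to 4, uses none of 1 to 4, and sets out from (triisopropylsilyloxy)acetaldehyde F3 (from ozonolysis of the bis-silyl ether of (Z)-but-2-ene-1,4-diol). Horner–Wadsworth–Emmons reaction with methyl 2-(dimethoxyphosphoryl)-2-methoxyacetate F4 (NaH, THF, 0 °C) would give methyl (Z)-2-methoxy-4-(triisopropylsilyloxy)but-2-enoate F5. i-Bu2AlH (CH2Cl2, −78 °C) would give (Z)-2-methoxy-4-(triisopropylsilyloxy)but-2-en-1-ol F6, and MnO2 would give (Z)-2-methoxy-4-(triisopropylsilyloxy)but-2-enal F7. γ-Deprotonation with KN(SiMe3)2 (THF, −78 °C) and trapping of the dienolate oxygen with t-BuCOCl would then come back to the route at 5.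

**Further compounds**

F1 | step 5 | 3-[(E)-but-2-enoyl]-1,3-oxazolidin-2-one | C/C=C/C(=O)N1CCOC1=O
F2 | step 5 | (1S,4S,5R,6R)-2-methoxy-6-methyl-5-(2-oxo-1,3-oxazolidine-3-carbonyl)-4-(triisopropylsilyloxy)cyclohex-2-en-1-yl pivalate | COC1=C[C@H](O[Si](C(C)C)(C(C)C)C(C)C)[C@H](C(=O)N2CCOC2=O)[C@@H](C)[C@@H]1OC(=O)C(C)(C)C
F0 | step 10 | none | none
F3 | step 4 | (triisopropylsilyloxy)acetaldehyde | O=CCO[Si](C(C)C)(C(C)C)C(C)C
F4 | step 4 | methyl 2-(dimethoxyphosphoryl)-2-methoxyacetate | COC(=O)C(OC)P(=O)(OC)OC
F5 | step 4 | methyl (Z)-2-methoxy-4-(triisopropylsilyloxy)but-2-enoate | COC(=O)/C(OC)=C/CO[Si](C(C)C)(C(C)C)C(C)C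
F6 | step 4 | (Z)-2-methoxy-4-(triisopropylsilyloxy)but-2-en-1-ol | OC/C(OC)=C/CO[Si](C(C)C)(C(C)C)C(C)C
F7 | step 4 | (Z)-2-methoxy-4-(triisopropylsilyloxy)but-2-enal | O=C/C(OC)=C/CO[Si](C(C)C)(C(C)C)C(C)C
A1 | direct plan | (2R,3R)-2-farnesyl-3-methyl-4-nitrobutanal | O=C[C@H](C/C=C(\C)CC/C=C(\C)CCC=C(C)C)[C@@H](C)C[N+](=O)[O-]
A2 | direct plan | (2R,3R)-2-farnesyl-5-methoxy-3-methyl-4-(triethylsilyloxy)hex-5-enoyl chloride | ClC(=O)[C@H](C/C=C(\C)CC/C=C(\C)CCC=C(C)C)[C@@H](C)C(O[Si](CC)(CC)CC)C(OC)=C
A3 | direct plan | (5R,6R)-6-farnesyl-3-methoxy-5-methyl-4-(triethylsilyloxy)cyclohex-2-en-1-one | COC1=CC(=O)[C@H](C/C=C(\C)CC/C=C(\C)CCC=C(C)C)[C@@H](C)C1O[Si](CC)(CC)CC
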